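**Strategy**

The quinone ring (C1 carbonyl between C2–OMe and C6–alkyl, C4 carbonyl, C3 and C5 as CH) is assembled last by a Dötz benzannulation with oxidative work-up. Its para-dioxygen pattern is read as carbene carbon (C4) plus inserted CO (C1), the C2 methoxy group as the β-substituent of an alkenylcarbene, and C5–H/C6–alkyl as a terminal alkyne that already carries the (R)-acetoxy side chain. In one operation the alkyne CH bonds to the carbene carbon (C5–C4) and the CO-derived carbon to the methoxy-bearing vinyl carbon (C1–C2); (NH4)2Ce(NO3)6 then unmasks the quinone. The precursors are an acyclic chromium carbene complex and heptadec-1-yn-4-yl acetate, made from (R)-epichlorohydrin.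

Key step: step 6

Remark on the chemistry: the side-chain carbinol centre of the target is (R), and its descriptor is unchanged along the whole sequence from (R)-epichlorohydrin. The same key step also forms the C6–C1 bond through the inserted CO.
Assumption: (Z)-1-bromo-2-methoxyethene is treated as not purchasable and is therefore made in step 4.

**Route**

Step 1
Reactants: 1 (R)-epichlorohydrin; 2 dodecylmagnesium bromide
Product: 3 (R)-1-chloropentadecan-2-ol
Conditions: C12H25MgBr (1.1 equiv), CuI (10 mol %), THF, −40 °C; then H2O
Reagents that add atoms: none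
Why: Copper-catalysed Grignard opening of the epoxide at its unsubstituted carbon (SN2) should outrun displacement of chloride, and the stereocentre of 1 is not touched, so it becomes C2 of 3 with the (R) descriptor unchanged.

Step 2
Reactants: 3 (R)-1-chloropentadecan-2-ol; 4 lithium acetylide ethylenediamine complex
Product: 6 (R)-heptadec-1-yn-4-ol, via epoxide 5 (not isolated)
Conditions: LiC≡CH·H2NCH2CH2NH2 (3 equiv), DMSO, 0 °C → rt; then H2O
Reagents that add atoms: none
Why: The alkoxide formed by the first equivalent should close to terminal epoxide 5 (intramolecular Williamson reaction), which the acetylide opens at the primary carbon (SN2 epoxide alkynylation), the carbinol centre being untouched in both events.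

Step 3
Reactants: 6 (R)-heptadec-1-yn-4-ol
Product: 7 (R)-heptadec-1-yn-4-yl acetate
Conditions: Ac2O, pyridine, DMAP (cat.), CH2Cl2, rt
Reagents that add atoms: acetic anhydride, CC(=O)OC(C)=O
Why: DMAP-catalysed O-acylation of the secondary alcohol breaks no bond to the stereocentre and installs the acetate of the target before the oxidant-sensitive ring exists.

Step 4
Reactants: 8 methyl vinyl ether
Product: 10 (Z)-1-bromo-2-methoxyethene, via dibromo ether 9 (not isolated)
Conditions: Br2, CH2Cl2, −78 °C; then PhNEt2, 95 °C, distillation
Reagents that add atoms: bromine, BrBr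
Why: Electrophilic bromination of the enol ether gives α-bromo ether 9, which should lose HBr through its oxocarbenium ion (dehydrohalogenation) to the 2-bromovinyl ether, the cis isomer being expected to prevail as is usual for 1,2-diheteroatom-substituted alkenes.

Step 5
Reactants: 10 (Z)-1-bromo-2-methoxyethene; 11 Cr(CO)6
Product: 14 pentacarbonyl[(2Z)-1,3-dimethoxyprop-2-en-1-ylidene]chromium, via vinyllithium 12 (not isolated), via lithium acylchromate 13 (not isolated)
Conditions: t-BuLi (2 equiv), Et2O, −78 °C; then Cr(CO)6, −78 → 0 °C; then Me3OBF4, CH2Cl2, 0 °C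
Reagents that add atoms: trimethyloxonium tetrafluoroborate, C[O+](C)C.F[B-](F)(F)F
Why: Bromine–lithium exchange with retention should give the oxygen-chelated Z-vinyllithium 12, which adds to a CO ligand of Cr(CO)6 to give acylate 13, and O-methylation with the hard oxonium salt completes the Fischer carbene synthesis.

Step 6
Reactants: 7 (R)-heptadec-1-yn-4-yl acetate; 14 pentacarbonyl[(2Z)-1,3-dimethoxyprop-2-en-1-ylidene]chromium
Product: 16 target, via dimethoxyphenol 15 (not isolated)
Conditions: 14 (1.3 equiv), THF, 50 °C, Ar; then (NH4)2Ce(NO3)6, MeCN/H2O, 0 °C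
Reagents that add atoms: water, O
Why: Heating opens a coordination site on chromium (loss of CO, helped by the hemilabile cis-methoxy oxygen), the terminal alkyne inserts into Cr=C with its CH end bonding to the carbene carbon (C5–C4) because the substituted end stays remote from the carbene substituents, a CO ligand inserts to give a chromium-bound dienylketene (C6–C1), and this closes to the six-membered ring by forming C1–C2, after which tautomerisation gives 4-methoxyphenol 15 as its Cr(CO)3 complex. This is the Dötz benzannulation of an alkenyl(alkoxy)carbene complex of chromium with a terminal alkyne, run with the usual oxidative work-up, in which tetravalent cerium strips the metal and water attacks the methoxy-bearing C4 of the oxidised phenol to release methanol and the para-quinone. The single ring is closed by a thermal 6π-electrocyclisation of the metal-bound dienylketene, a formal [3+2+1] assembly. No stereocentre is created, and the acetoxy-bearing centre, two atoms from the ring, is not involved. The step needs regiocontrol of alkyne insertion, secured by the terminal alkyne (H against a branched alkyl chain), phenol formation over cyclopentannulation, which is the normal course for alkenyl complexes of chromium in THF, and para- over ortho-quinone formation, expected because the C4 oxygen is para to the free hydroxyl.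

**Compound list**

1 | (R)-epichlorohydrin | ClC[C@H]1CO1 | starting material
2 | dodecylmagnesium bromide | CCCCCCCCCCCC[Mg]Br | starting material
3 | (R)-1-chloropentadecan-2-ol | CCCCCCCCCCCCC[C@H](CCl)O | intermediate
4 | lithium acetylide ethylenediamine complex | [Li]C#C.NCCN | starting material
5 | (R)-2-tridecyloxirane | CCCCCCCCCCCCC[C@@H]1CO1 | intermediate (not isolated)
6 | (R)-heptadec-1-yn-4-ol | CCCCCCCCCCCCC[C@H](CC#C)O | intermediate
7 | (R)-heptadec-1-yn-4-yl acetate | CCCCCCCCCCCCC[C@H](CC#C)OC(C)=O | intermediate
8 | methyl vinyl ether | COC=C | starting material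
9 | 1,2-dibromo-1-methoxyethane (racemic) | COC(Br)CBr | intermediate (not isolated)
10 | (Z)-1-bromo-2-methoxyethene | CO/C=C\Br | intermediate
11 | Cr(CO)6, hexacarbonylchromium | O=C=[Cr](=C=O)(=C=O)(=C=O)(=C=O)=C=O | starting material
12 | (Z)-2-methoxyvinyllithium | CO/C=C\[Li] | intermediate (not isolated)
13 | lithium pentacarbonyl[(2Z)-3-methoxy-1-oxidoprop-2-en-1-ylidene]chromate | [Li+].CO/C=C\C([O-])=[Cr](=C=O)(=C=O)(=C=O)(=C=O)=C=O | intermediate (not isolated)
14 | pentacarbonyl[(2Z)-1,3-dimethoxyprop-2-en-1-ylidene]chromium, (CO)5Cr=C(OMe)–CH=CH–OMe | CO/C=C\C(OC)=[Cr](=C=O)(=C=O)(=C=O)(=C=O)=C=O | intermediate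
15 | (R)-1-(2-hydroxy-3,5-dimethoxyphenyl)pentadecan-2-yl acetate (held on Cr(CO)3 until the oxidation) | CCCCCCCCCCCCC[C@H](Cc1cc(OC)cc(OC)c1O)OC(C)=O | intermediate (not isolated)
16 | (R)-1-(5-methoxy-3,6-dioxocyclohexa-1,4-dien-1-yl)pentadecan-2-yl acetate | CCCCCCCCCCCCC[C@H](CC1=CC(=O)C=C(OC)C1=O)OC(C)=O | target

**Count**

Total steps: 6. Longest linear sequence: 4 steps (1, 2, 3, 6); the carbene branch (4, 5) joins at step 6.

**Steps most likely to fail**

Step 6. The donor β-methoxy group may retard CO insertion after the alkyne has inserted, so that the vinylcarbene intermediate closes to five-membered-ring products or furans instead of the phenol; in the oxidation, water may also add ortho to the hydroxyl instead of para. The fallback uses no carbene chemistry and sets out from chlorohydrin 3. It is closed with NaOH in Et2O/H2O to epoxide 5, which is now isolated. Epoxide 5 is opened at its CH2 carbon by 3,5-(MeO)2C6H3MgBr with CuI catalysis in THF to give (R)-1-(3,5-dimethoxyphenyl)pentadecan-2-ol F1. One methyl ether is cleaved with NaSEt in hot DMF to give (R)-3-(2-hydroxypentadecyl)-5-methoxyphenol F2. Oxidation para to the phenol with (KSO3)2NO in KH2PO4-buffered aqueous acetone should give (R)-2-(2-hydroxypentadecyl)-6-methoxy-1,4-benzoquinone F3. Acetylation with Ac2O and pyridine returns to the route at target 16.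

Step 5. The vinyllithium may lose LiOMe by β-elimination before it adds to Cr(CO)6, and the electrophilic complex may suffer addition–elimination at its β-carbon during alkylation and work-up. The fallback avoids organolithium chemistry and sets out from methyl vinyl ether 8 and Cr(CO)6 11. Ether 8 is acylated with oxalyl chloride to (E)-4-methoxy-2-oxobut-3-enoyl chloride F4, which on heating loses CO to give (E)-3-methoxyacryloyl chloride F5. Complex 11 is reduced with NaC10H8 (sodium naphthalenide) in THF at −78 °C to disodium pentacarbonylchromate F6, which is acylated by F5 to sodium pentacarbonyl[(2E)-3-methoxy-1-oxidoprop-2-en-1-ylidene]chromate F7. O-Methylation with Me3OBF4 gives pentacarbonyl[(2E)-1,3-dimethoxyprop-2-en-1-ylidene]chromium F8. F8 takes the place of 14 in step 6, where the alkene geometry is lost on aromatisation, so the route is rejoined at 16.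

Step 4. The enol ether may polymerise under the HBr set free, the volatile product may be lost on distillation, and geometric control in the elimination may be incomplete. The fallback sets out from 8: NBS in MeOH gives 2-bromo-1,1-dimethoxyethane F9 (also an article of commerce). Elimination of methanol with Me3SiOTf and i-Pr2NEt in CH2Cl2 returns to the route at 10, as a Z/E mixture. Only the Z isomer is expected to survive as the lithium reagent in step 5.

**Further compounds**

F1 | step 6 | (R)-1-(3,5-dimethoxyphenyl)pentadecan-2-ol | CCCCCCCCCCCCC[C@H](Cc1cc(OC)cc(OC)c1)O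
F2 | step 6 | (R)-3-(2-hydroxypentadecyl)-5-methoxyphenol | CCCCCCCCCCCCC[C@H](Cc1cc(O)cc(OC)c1)O
F3 | step 6 | (R)-2-(2-hydroxypentadecyl)-6-methoxy-1,4-benzoquinone | CCCCCCCCCCCCC[C@H](CC1=CC(=O)C=C(OC)C1=O)O
F4 | step 5 | (E)-4-methoxy-2-oxobut-3-enoyl chloride | CO/C=C/C(=O)C(Cl)=O
F5 | step 5 | (E)-3-methoxyacryloyl chloride | CO/C=C/C(Cl)=O
F6 | step 5 | disodium pentacarbonylchromate, Na2Cr(CO)5 | [Na+].[Na+].O=C=[Cr-2](=C=O)(=C=O)(=C=O)=C=O
F7 | step 5 | sodium pentacarbonyl[(2E)-3-methoxy-1-oxidoprop-2-en-1-ylidene]chromate | [Na+].CO/C=C/C([O-])=[Cr](=C=O)(=C=O)(=C=O)(=C=O)=C=O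
F8 | step 5 | pentacarbonyl[(2E)-1,3-dimethoxyprop-2-en-1-ylidene]chromium | CO/C=C/C(OC)=[Cr](=C=O)(=C=O)(=C=O)(=C=O)=C=O
F9 | step 4 | 2-bromo-1,1-dimethoxyethane | COC(OC)CBr
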